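## The problem

The target is a compact pentacycle, lettered here as follows. Ring A consists of C-a (carrying the exocyclic methylene), C-b (the acetoxy carbon), C-c (a CH2), C-d (a quaternary carbon carrying the lactone OCH2), C-e (the central CH) and C-f (the methyl quaternary carbon). Ring A is fused through C-d–C-e to cyclohexene ring B (C-d, C-j, C-i, C-h, C-g, C-e) and through C-e–C-f to the seven-membered ketone ring C (C-e, C-g, furan C-2, furan C-3, C=O, C-k, C-f). A γ-lactone spans C-d and the sp2 carbon C-j, so C-e belongs to all three carbocycles.

There are five stereocentres (C-b, C-d, C-e, C-f, C-g), two of them quaternary. C-d, C-e and C-g place the furyl group, the C-e–C-f bond and the C-d–C-c bond on one face of ring B, so every ring fusion is cis. This crowded array is contra-steric for stepwise bond formation and is best laid down in one concerted event. After that, C-g can steer C-f through the furan, and the finished cage can steer C-b.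

The fragile parts are the furan (acid, electrophilic oxidants), the allylic acetate next to the exocyclic alkene, the alkylidene lactone (a second Michael acceptor) and C-e, which can epimerise whenever it is α or γ to a carbonyl.

The feature that opens the strategy is that C-f is β to the oxygen-bearing C-b (through C-a) and is also bonded to C-k, the α-methylene of the furyl ketone. A ring A enone C-f=C-a–C-b=O is therefore the natural acceptor for the enolate of a furyl methyl ketone held on C-g. The enolate this addition leaves behind is exactly the C-a/C-b enolate needed to attach the exocyclic methylene.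

## Retrosynthesis

**Endgame.** The allylic acetate with its exocyclic alkene is the most sensitive part and is made last. Acetate 27 comes from alcohol 26, 26 from the exo-methylene enone 25 by 1,2-reduction, and 25 from the silyl enol ether 22 by aminomethylation and elimination at C-a. A late olefination of a C-a ketone would need an α-oxygenated 1,2-dicarbonyl pattern that nothing else in the route provides. The enol ether 22 already marks C-a as the nucleophilic carbon, and its oxygen becomes the acetate oxygen.

**Key disconnection.** In 22 the bond C-f–C-k is cut. This removes ring C and the methyl quaternary centre at once and leads to 21, a ring A β-methyl enone with a furyl ketone silyl enol ether on C-g. Neighbouring cuts are weaker: acylation of furan C-3 would compete with the more reactive C-5, and a cut at C-a–C-b gives no handle for the quaternary centre. The forward reaction must be a 1,4-addition to a fully substituted β-carbon that keeps the silyl group on the new enolate.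

**The nucleophile.** The enol ether of 21 is traced to methyl ketone 19, and the acetyl group to the bromide 17 by Stille coupling with an acetyl-anion equivalent. A bromine at furan C-3 is an inert placeholder through the organometallic, hydride and oxidation steps that a ketone or ester would not survive. The forward step must enolise the methyl ketone in the presence of the ring A enone.

**Ring A enone.** The enone of 17 is cut at C-f–CH3 with a 1,3-shift of oxygen. It derives from the tertiary allylic alcohol 16 (oxidative transposition), which goes back to enone 9 and ketone 7 (methyl addition, dehydrogenation). Closing ring A by aldol condensation of an acetonyl and an acetyl arm would give the same enone but can also close the other way round. The alkylative transposition is regiochemically unambiguous and keeps ring A intact from the start.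

**Lactone.** The alkylidene lactone of 16 is simplified to the saturated, non-conjugated lactone 15 (double-bond shift), then to triol 12 and the ester 10 via 11. The ester that activates the dienophile becomes the lactone OCH2, and a CH2O group on the diene becomes the lactone carbonyl. The forward oxidation has to choose the less hindered of two primary alcohols.

**Ring B.** Ketone 7 is cut at C-d–C-j and C-e–C-g into the dienyl silyl ether 5 and methyl 3-oxocyclohex-1-ene-1-carboxylate 6. An endo Diels–Alder reaction of a cyclic dienophile is the one event that puts the furyl group, the C-e–C-f bond and the C-d–C-c bond on the same face of ring B. It also forms the quaternary C-d and offers a point for asymmetric catalysis.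

**Diene.** Diene 5 comes from dienol 4 and dienoate 3, which is made by vinylogous Horner–Wadsworth–Emmons olefination of 3-bromofuran-2-carbaldehyde 1 with phosphonate 2.

## Roads not taken

**Alternative 1:** The cut is the C-g–C-e bond. A pendant aldehyde on an achiral spirolactone cyclohexadienone is converted by (S)-2-[diphenyl(trimethylsilyloxy)methyl]pyrrolidine into an enamine that adds to one of the two enantiotopic enone β-carbons, closing ring B and giving the cis-fused lactone enone aldehyde A1.
- Merits: a short, catalytic entry from a flat precursor, with three stereocentres and the absolute configuration set in one well-founded step.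
- Weak points: in A1 the ring A carbonyl sits on C-a and not on C-b, C-f is an unsubstituted CH2, and the furan does not exist. The oxygen must be moved, two carbon substituents must be placed on C-f, and a 2,3-disubstituted furan must be grown from the aldehyde.
- Comparison: as a way of fixing absolute configuration this road is better founded than the cycloaddition of step 4. Against that, 7 already holds the complete furan, the correct ring A oxygen position and the carbon that becomes the lactone carbonyl, and C-f is later formed under tether control.

**Alternative 2:** The cut is the C-f–C-e bond. The potassium alkoxide (KH, 18-crown-6) of an alkenyl carbinol on a bicyclic frame derived from a masked o-benzoquinone undergoes a [3,3] shift that closes ring A as its ketone enolate and gives the cis-decalin keto lactone A2.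
- Merits: a stereospecific pericyclic construction of the quaternary C-f together with C-e, with the ring A ketone already on C-b.
- Weak points: in A2 C-g is still sp2, so its configuration must be set later by reducing a furyl-substituted alkene from the correct face. A ketal on C-c has to be excised, and the lactone double bond is missing. Ring C would have to be closed by acylating furan C-3 in competition with C-5. Cycloadditions of masked o-benzoquinones have no established catalytic enantiocontrol.
- Comparison: for the quaternary centre alone this is the safer construction, since no conjugate addition to a fully substituted β-carbon is needed. The chosen plan sets against it that ring C and C-f form in one step with both carbonyls in place, no surplus oxygen is carried, and ring B has the right oxidation pattern from the outset.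

**Alternative 3:** The cut is the C-a–C-b bond. CrCl2 with catalytic NiCl2 turns a 1-iodovinyl group on C-f into a vinylchromium species that adds to an aldehyde on the C-c arm, closing ring A and giving the allylic alcohol A3, which is identical with 26.
- Merits: mild and aldehyde-selective in the presence of the furyl ketone and the lactone. It delivers the exocyclic methylene and the carbinol in one step, so the finish is shorter than the Mannich/elimination/reduction sequence chosen here.
- Weak points: the precursor must already contain ring C and a quaternary C-f bearing methyl and iodovinyl groups. Without the ring A enone there is no conjugate-addition handle or tether to set C-f relative to C-e. The configuration at C-b is decided in the ring closure with no more certainty than in a hydride reduction.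
- Comparison: the chosen plan accepts the longer finish because the ring A enone serves twice, as acceptor for the quaternary centre and as source of the regiodefined enolate.

Key step: step 14

Remark on the chemistry: compounds 1, 2 and 6 are taken as purchasable; 6 is otherwise available in one operation by allylic oxidation of methyl cyclohex-1-ene-1-carboxylate.

Remark on the chemistry: asymmetric induction in step 4 is expected by analogy with the α-C–H···O binding model of enone–oxazaborolidinium complexes; the catalyst enantiomer is chosen to deliver adduct 7.

## Steps

Step 1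
Reactants: 1 3-bromofuran-2-carbaldehyde; 2 triethyl (E)-4-phosphonobut-2-enoate
Product: 3 ethyl (2E,4E)-5-(3-bromofuran-2-yl)penta-2,4-dienoate
Conditions: LiN(SiMe3)2, THF, −78 → 0 °C
Reagents that add atoms: none
Why: Vinylogous Horner–Wadsworth–Emmons olefination; the lithiated phosphonate reacts at its phosphorus-bearing carbon with the aromatic aldehyde and the stabilised anion should give the (2E,4E)-dienoate, the C–Br bond being inert to the amide base at low temperature.

Step 2
Reactants: 3 ethyl (2E,4E)-5-(3-bromofuran-2-yl)penta-2,4-dienoate
Product: 4 (2E,4E)-5-(3-bromofuran-2-yl)penta-2,4-dien-1-ol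
Conditions: i-Bu2AlH (2.5 equiv), CH2Cl2, −78 °C; aq. KNaC4H4O6 work-up
Reagents that add atoms: none
Why: 1,2-Reduction of a conjugated ester by i-Bu2AlH at low temperature stops at the dienol and touches neither the diene nor the aryl bromide.

Step 3
Reactants: 4 (2E,4E)-5-(3-bromofuran-2-yl)penta-2,4-dien-1-ol
Product: 5 tert-butyl{[(2E,4E)-5-(3-bromofuran-2-yl)penta-2,4-dien-1-yl]oxy}dimethylsilane
Conditions: t-BuMe2SiCl, imidazole, DMF, rt
Reagents that add atoms: tert-butyldimethylsilyl chloride, CC(C)(C)[Si](C)(C)Cl
Why: Standard silylation of a primary alcohol; the bulky silyl ether is a poor Lewis base and is stable to the Lewis acid, amide base, organocerium and hydride reagents that follow.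

Step 4
Reactants: 5 tert-butyl{[(2E,4E)-5-(3-bromofuran-2-yl)penta-2,4-dien-1-yl]oxy}dimethylsilane; 6 methyl 3-oxocyclohex-1-ene-1-carboxylate
Product: 7 methyl 4-(3-bromofuran-2-yl)-1-{[tert-butyl(dimethyl)silyl]oxymethyl}-5-oxo-1,4,4a,5,6,7,8,8a-octahydronaphthalene-8a-carboxylate (cis-fused; furyl, CH2OSi and both ring A bonds on one face of ring B; absolute configuration as in the SMILES)
Conditions: tetrahydro-1-(2-methylphenyl)-3,3-diphenyl-1H,3H-pyrrolo[1,2-c][1,3,2]oxazaborole (20 mol%, using the enantiomer that gives 7), HN(SO2CF3)2 (17 mol%), CH2Cl2, −78 → −20 °C
Reagents that add atoms: none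
Why: Catalytic enantioselective Diels–Alder reaction of a cyclic enone under cationic oxazaborolidine activation: the Lewis acid binds the ketone, so the CH2OSi-bearing diene terminus C-j bonds to the ester-bearing β-carbon C-d and the furyl-bearing terminus C-g to the α-carbon C-e. The endo transition state with ring A under the (E,E)-diene places the furyl group cis to the C-e–C-f bond and the cyclic dienophile makes the ring fusion cis, which sets C-d, C-e and C-g (and the temporary centre C-j) in the relative configuration of the target, while the catalyst selects the enone face and so the absolute configuration. The bromine at furan C-3 disfavours the competing vinylfuran diene.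

Step 5
Reactants: 7 the cis-fused keto ester of step 4
Product: 9 methyl 4-(3-bromofuran-2-yl)-1-{[tert-butyl(dimethyl)silyl]oxymethyl}-5-oxo-1,4,4a,5,8,8a-hexahydronaphthalene-8a-carboxylate, via lithium enolate 8 (not isolated)
Conditions: LiN(i-Pr)2, THF, −78 °C; then PhS(Cl)=N-t-Bu, −78 °C
Reagents that add atoms: none
Why: One-pot ketone dehydrogenation (Mukaiyama dehydrogenation with N-tert-butylbenzenesulfinimidoyl chloride): kinetic deprotonation occurs at the C-a methylene and not at the hindered ring-fusion CH, and sulfur transfer followed by syn-elimination at −78 °C gives the enone without epimerising C-e. Since C-d is quaternary the new double bond can form only towards C-b, and no zerovalent palladium is generated that could insert into the C–Br bond.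

Step 6
Reactants: 9 the enone ester of step 5
Product: 10 methyl 4-(3-bromofuran-2-yl)-1-{[tert-butyl(dimethyl)silyl]oxymethyl}-5-hydroxy-5-methyl-1,4,4a,5,8,8a-hexahydronaphthalene-8a-carboxylate (either configuration at the new carbinol carbon)
Conditions: MeLi, CeCl3, THF, −78 °C
Reagents that add atoms: methyllithium, [Li]C
Why: Organocerium 1,2-addition to an enone; the reagent is non-basic and chemoselective for the ketone over the hindered ester and the aryl bromide, and the new carbinol centre is lost again at step 11.

Step 7
Reactants: 10 the tertiary allylic alcohol of step 6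
Product: 11 4-(3-bromofuran-2-yl)-1-{[tert-butyl(dimethyl)silyl]oxymethyl}-8a-(hydroxymethyl)-5-methyl-1,4,4a,5,8,8a-hexahydronaphthalen-5-ol
Conditions: LiAlH4, THF, 0 °C → rt; aq. NaOH work-up
Reagents that add atoms: none
Why: Hydride reduction of the neopentyl ester to the CH2OH group that becomes the lactone OCH2; should the tertiary alkoxide of step 6 have acylated itself on the ester, the same diol results, and the aryl bromide and silyl ether are inert at this temperature.

Step 8
Reactants: 11 the silyl ether diol of step 7
Product: 12 4-(3-bromofuran-2-yl)-1,8a-bis(hydroxymethyl)-5-methyl-1,4,4a,5,8,8a-hexahydronaphthalen-5-ol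
Conditions: Bu4NF, THF, 0 °C → rt
Reagents that add atoms: none
Why: Fluoride cleavage of the primary silyl ether frees the second primary alcohol for the oxidative lactonisation.

Step 9
Reactants: 12 the triol of step 8
Product: 15 hydroxy lactone (ring A tertiary allylic alcohol; ring B C-i=C-h alkene; γ-lactone trans-fused at C-d/C-j), via hydroxy aldehyde 13 (not isolated), via lactol 14 (not isolated)
Conditions: 2,2,6,6-tetramethylpiperidin-1-oxyl (10 mol%), PhI(OAc)2 (2.5 equiv), CH2Cl2, rt
Reagents that add atoms: none
Why: Oxoammonium-mediated oxidative lactonisation of a 1,4-diol: the primary alcohol on the tertiary carbon C-j should be oxidised faster than the neopentyl alcohol on quaternary C-d, the hydroxy aldehyde closes to the five-membered lactol, and the lactol is oxidised to the lactone with its carbonyl on the C-j side. The tertiary allylic alcohol is not oxidised under these conditions.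

Step 10
Reactants: 15 the non-conjugated hydroxy lactone of step 9
Product: 16 conjugated hydroxy lactone (ring A tertiary allylic alcohol; alkylidene lactone C-j=C-i; 3-bromofuran-2-yl on C-g)
Conditions: 1,8-diazabicyclo[5.4.0]undec-7-ene (0.3 equiv), CH2Cl2, rt
Reagents that add atoms: none
Why: Base-mediated isomerisation of a β,γ-unsaturated lactone into conjugation; C-d is quaternary, so C-j=C-i is the only conjugated position, and the temporary stereocentre at C-j disappears together with the strained trans lactone fusion.

Step 11
Reactants: 16 the conjugated hydroxy lactone of step 10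
Product: 17 bromofuryl enone lactone (ring A 3-methylcyclohex-2-enone with C-b=O and C-f=C-a; alkylidene lactone; 3-bromofuran-2-yl on C-g)
Conditions: [C5H5NH][CrO3Cl] (pyridinium chlorochromate), 4 Å molecular sieves, CH2Cl2, rt
Reagents that add atoms: pyridinium chlorochromate, [O-][Cr](=O)(=O)Cl.c1cc[nH+]cc1
Why: Dauben–Babler oxidative 1,3-transposition: the chromate ester of the tertiary allylic alcohol undergoes a [3,3] shift to C-b and is oxidised there, which gives the β-methyl enone with no regiochemical ambiguity. The bromine lowers the electron density of the furan towards the oxidant.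

Step 12
Reactants: 17 the bromofuryl enone lactone of step 11
Product: 19 acetylfuryl enone lactone (as 17 but 3-acetylfuran-2-yl on C-g), via ethoxyvinylfuran 18 (not isolated)
Conditions: Bu3SnC(OEt)=CH2, Pd(PPh3)4 (5 mol%), toluene, 100 °C; then 1 M HCl, THF, rt
Reagents that add atoms: tributyl(1-ethoxyvinyl)stannane, CCCC[Sn](CCCC)(CCCC)C(=C)OCC; water, O
Why: Stille coupling of a heteroaryl bromide with a masked acetyl anion, followed by mild hydrolysis of the enol ether; the neutral conditions leave the enone, the lactone and the stereocentres untouched.

Step 13
Reactants: 19 the acetylfuryl enone lactone of step 12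
Product: 21 enone silyl enol ether (as 19 but 3-[1-(tert-butyldimethylsilyloxy)vinyl]furan-2-yl on C-g), via lithium enolate 20 (not isolated)
Conditions: LiN(SiMe3)2 (1.05 equiv), THF, −78 °C; then t-BuMe2SiOTf, −78 °C; Et3N quench
Reagents that add atoms: tert-butyldimethylsilyl trifluoromethanesulfonate, CC(C)(C)[Si](C)(C)OS(=O)(=O)C(F)(F)F
Why: Kinetic enolisation with a hindered amide base and O-silylation; the aryl methyl ketone carries the most acidic and least hindered protons, whereas the ring A α′-methylene is neopentyl, the γ-positions are hindered and the lactone γ-protons are less acidic. Silylation by the triflate at −78 °C should outrun intramolecular addition of the lithium enolate.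

Step 14
Reactants: 21 the enone silyl enol ether of step 13
Product: 22 pentacyclic ring A tert-butyldimethylsilyl enol ether (C-b–O–Si with C-a=C-b; ring C ketone; methyl on C-f cis to H on C-e)
Conditions: HN(SO2CF3)2 (5 mol%), CH2Cl2, −78 → −40 °C; Et3N quench
Reagents that add atoms: none
Why: Intramolecular Mukaiyama–Michael addition under silyl triflimide catalysis: HN(SO2CF3)2 protodesilylates a trace of 21 to give t-BuMe2SiN(SO2CF3)2, which silylates the ring A enone oxygen; the enol ether carbon C-k then attacks the β-carbon C-f, and the silyl group of the resulting oxocarbenium ion passes to the next enone, so that the C-b oxygen ends as the silyl enol ether and the furyl carbonyl is restored (net silyl transfer). The closest known reaction type is the catalytic Mukaiyama–Michael addition of silyl enol ethers to β,β-disubstituted cyclic enones, which forms quaternary carbons and returns isolable silyl enol ethers; stoichiometric TiCl4 is avoided because it would leave a titanium enolate and discard the silyl group. Ring C closes in the 7-(enolendo)-exo-trig mode, the acceptor double bond C-f=C-a lying outside the new ring. The only new stereocentre, C-f, is controlled by the tether: the nucleophile hangs from C-g through the rigid furan, so C-k can reach only the enone face syn to C-g, which makes ring C cis-fused and leaves the methyl group cis to the hydrogen on C-e. Site selectivity between the two Michael acceptors is needed: the ketone is far more Lewis basic than the lactone and its β-carbon is reached through a seven-membered transition state, whereas attack at the lactone β-carbon C-i would give a bridged ring and 1,2-addition at C-b a nine-membered ring. The position of the new enol ether double bond (C-a=C-b, not C-b=C-c) follows from the mechanism and is kept by quenching cold with Et3N.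

Step 15
Reactants: 22 the pentacyclic silyl enol ether of step 14
Product: 25 pentacyclic exo-methylene enone (C-a=CH2 conjugated with C-b=O), via Mannich base 23 (not isolated), via ammonium iodide 24 (not isolated)
Conditions: [Me2N=CH2]I, CH2Cl2, rt; then MeI, MeOH/CH2Cl2, rt; then aq. NaHCO3, rt
Reagents that add atoms: N,N-dimethylmethyleneiminium iodide, C=[N+](C)C.[I-]
Why: Eschenmoser methylenation: the iminium ion reacts at C-a, the carbon marked by the enol ether of step 14, and N-methylation followed by base-induced elimination gives the α-methylene ketone. C-f is quaternary, so the double bond cannot move into the ring.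

Step 16
Reactants: 25 the exo-methylene enone of step 15
Product: 26 deacetyl CNP0273675.2 (allylic alcohol at C-b; hydroxyl cis to the ring B and ring C bonds at C-d and C-f)
Conditions: NaBH4, CeCl3·7H2O, MeOH, −78 °C
Reagents that add atoms: none
Why: Luche 1,2-reduction; the cross-conjugated enone should react ahead of the hindered, furan-deactivated ring C ketone and the lactone, and CeCl3 suppresses conjugate reduction. Hydride is expected to enter from the convex face of the all-cis cage (the face of the central hydrogen, the methyl group and the lactone CH2), which places the hydroxyl as in the target.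

Step 17
Reactants: 26 deacetyl CNP0273675.2
Product: 27 CNP0273675.2
Conditions: Ac2O, Et3N, 4-(dimethylamino)pyridine (10 mol%), CH2Cl2, 0 °C → rt
Reagents that add atoms: acetic anhydride, CC(=O)OC(C)=O
Why: Nucleophile-catalysed acylation of a hindered secondary allylic alcohol under mild basic conditions that ionise neither the allylic system nor the lactone.

## Compound list

1 | 3-bromofuran-2-carbaldehyde | O=Cc1occc1Br | starting material
2 | triethyl (E)-4-phosphonobut-2-enoate | CCOC(=O)/C=C/CP(=O)(OCC)OCC | starting material
3 | ethyl (2E,4E)-5-(3-bromofuran-2-yl)penta-2,4-dienoate | CCOC(=O)/C=C/C=C/c1occc1Br | intermediate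
4 | (2E,4E)-5-(3-bromofuran-2-yl)penta-2,4-dien-1-ol | OC/C=C/C=C/c1occc1Br | intermediate
5 | tert-butyl{[(2E,4E)-5-(3-bromofuran-2-yl)penta-2,4-dien-1-yl]oxy}dimethylsilane | CC(C)(C)[Si](C)(C)OC/C=C/C=C/c1occc1Br | intermediate
6 | methyl 3-oxocyclohex-1-ene-1-carboxylate | COC(=O)C1=CC(=O)CCC1 | starting material
7 | methyl 4-(3-bromofuran-2-yl)-1-{[tert-butyl(dimethyl)silyl]oxymethyl}-5-oxo-1,4,4a,5,6,7,8,8a-octahydronaphthalene-8a-carboxylate, cis-fused, furyl/CH2OSi/ring A bonds on one face of ring B | O=C1CCC[C@@]2(C(=O)OC)[C@@H](CO[Si](C)(C)C(C)(C)C)C=C[C@@H](c3occc3Br)[C@@H]12 | intermediate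
8 | lithium enolate of 7 (C-f–O–Li, C-f=C-a) | [Li]OC1=CCC[C@@]2(C(=O)OC)[C@@H](CO[Si](C)(C)C(C)(C)C)C=C[C@@H](c3occc3Br)[C@@H]12 | intermediate (not isolated)
9 | methyl 4-(3-bromofuran-2-yl)-1-{[tert-butyl(dimethyl)silyl]oxymethyl}-5-oxo-1,4,4a,5,8,8a-hexahydronaphthalene-8a-carboxylate | O=C1C=CC[C@@]2(C(=O)OC)[C@@H](CO[Si](C)(C)C(C)(C)C)C=C[C@@H](c3occc3Br)[C@@H]12 | intermediate
10 | methyl 4-(3-bromofuran-2-yl)-1-{[tert-butyl(dimethyl)silyl]oxymethyl}-5-hydroxy-5-methyl-1,4,4a,5,8,8a-hexahydronaphthalene-8a-carboxylate (either configuration at the carbinol carbon) | CC1(O)C=CC[C@@]2(C(=O)OC)[C@@H](CO[Si](C)(C)C(C)(C)C)C=C[C@@H](c3occc3Br)[C@@H]12 | intermediate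
11 | 4-(3-bromofuran-2-yl)-1-{[tert-butyl(dimethyl)silyl]oxymethyl}-8a-(hydroxymethyl)-5-methyl-1,4,4a,5,8,8a-hexahydronaphthalen-5-ol | CC1(O)C=CC[C@@]2(CO)[C@@H](CO[Si](C)(C)C(C)(C)C)C=C[C@@H](c3occc3Br)[C@@H]12 | intermediate
12 | 4-(3-bromofuran-2-yl)-1,8a-bis(hydroxymethyl)-5-methyl-1,4,4a,5,8,8a-hexahydronaphthalen-5-ol | CC1(O)C=CC[C@@]2(CO)[C@@H](CO)C=C[C@@H](c3occc3Br)[C@@H]12 | intermediate
13 | 4-(3-bromofuran-2-yl)-5-hydroxy-8a-(hydroxymethyl)-5-methyl-1,4,4a,5,8,8a-hexahydronaphthalene-1-carbaldehyde | CC1(O)C=CC[C@@]2(CO)[C@@H](C=O)C=C[C@@H](c3occc3Br)[C@@H]12 | intermediate (not isolated)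
14 | lactol of 13 (five-membered cyclic hemiacetal between the aldehyde and the CH2OH on C-d; anomers) | CC1(O)C=CC[C@@]23COC(O)[C@H]2C=C[C@@H](c2occc2Br)[C@@H]13 | intermediate (not isolated)
15 | hydroxy lactone: ring A tertiary allylic alcohol, ring B C-i=C-h alkene, saturated γ-lactone trans-fused at C-d/C-j, 3-bromofuran-2-yl on C-g | CC1(O)C=CC[C@@]23COC(=O)[C@H]2C=C[C@@H](c2occc2Br)[C@@H]13 | intermediate
16 | conjugated hydroxy lactone: as 15 but alkylidene lactone C-j=C-i | CC1(O)C=CC[C@@]23COC(=O)C2=CC[C@@H](c2occc2Br)[C@@H]13 | intermediate
17 | bromofuryl enone lactone: ring A 3-methylcyclohex-2-enone (C-b=O, C-f=C-a), alkylidene lactone, 3-bromofuran-2-yl on C-g | CC1=CC(=O)C[C@@]23COC(=O)C2=CC[C@@H](c2occc2Br)[C@@H]13 | intermediate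
18 | as 17 but 3-(1-ethoxyvinyl)furan-2-yl on C-g | CC1=CC(=O)C[C@@]23COC(=O)C2=CC[C@@H](c2occc2C(=C)OCC)[C@@H]13 | intermediate (not isolated)
19 | as 17 but 3-acetylfuran-2-yl on C-g | CC1=CC(=O)C[C@@]23COC(=O)C2=CC[C@@H](c2occc2C(C)=O)[C@@H]13 | intermediate
20 | lithium enolate of the furyl methyl ketone of 19 | CC1=CC(=O)C[C@@]23COC(=O)C2=CC[C@@H](c2occc2C(=C)O[Li])[C@@H]13 | intermediate (not isolated)
21 | enone silyl enol ether: as 17 but 3-[1-(tert-butyldimethylsilyloxy)vinyl]furan-2-yl on C-g | CC1=CC(=O)C[C@@]23COC(=O)C2=CC[C@@H](c2occc2C(=C)O[Si](C)(C)C(C)(C)C)[C@@H]13 | intermediate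
22 | pentacyclic ring A silyl enol ether (C-b–OSi, C-a=C-b; ring C ketone; methyl cis to H on C-e) | CC(C)(C)[Si](C)(C)OC1=C[C@]2(C)CC(=O)c3ccoc3[C@@H]3CC=C4C(=O)OC[C@@]4(C1)[C@H]23 | intermediate
23 | Mannich base: pentacyclic C-b ketone with CH2NMe2 on C-a (epimers at C-a) | CN(C)CC1C(=O)C[C@@]23COC(=O)C2=CC[C@H]2c4occc4C(=O)C[C@]1(C)[C@H]23 | intermediate (not isolated)
24 | trimethylammonium iodide of 23 | C[N+](C)(C)CC1C(=O)C[C@@]23COC(=O)C2=CC[C@H]2c4occc4C(=O)C[C@]1(C)[C@H]23.[I-] | intermediate (not isolated)
25 | pentacyclic exo-methylene enone (C-a=CH2, C-b=O) | C=C1C(=O)C[C@@]23COC(=O)C2=CC[C@H]2c4occc4C(=O)C[C@]1(C)[C@H]23 | intermediate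
26 | deacetyl CNP0273675.2 | C=C1[C@@H](O)C[C@@]23COC(=O)C2=CC[C@H]2c4occc4C(=O)C[C@]1(C)[C@H]23 | intermediate
27 | CNP0273675.2 | C=C1[C@@H](OC(C)=O)C[C@@]23COC(=O)C2=CC[C@H]2c4occc4C(=O)C[C@]1(C)[C@H]23 | target

## Step count and least certain steps

Total number of steps: 17. Longest linear sequence: 17 steps (1 → 27); 2 and 6 are bought.

**Step 14 (key step).** The fully substituted β-carbon may be too poor an acceptor, so that protodesilylation of the enol ether back to the methyl ketone outruns C–C bond formation. Attack at the lactone β-carbon or proton-mediated equilibration of the new enol ether to the C-b=C-c isomer would also defeat the step. Fallback: the route sets out from 19 and uses the metal enolate instead of Lewis acid catalysis. Treatment with KN(SiMe3)2 in THF at −78 °C with t-BuMe2SiCl present, then warming, forms the furyl ketone potassium enolate F1. This adds to C-f in an anionic 7-exo Michael reaction, and the regiodefined ring A potassium enolate F2 is silylated on oxygen as it forms. The route is rejoined at 22.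

**Step 4.** Enantioselection may be low for this β-ester enone. The cycloaddition at a fully substituted β-carbon with a 1,4-disubstituted diene may be slow enough for acid-induced loss of the allylic silyl ether to compete. Fallback: the cycloaddition is run without asymmetric induction (EtAlCl2, CH2Cl2, −78 °C). The racemate, that is 7 together with its mirror image F3, is separated by preparative chromatography on a chiral stationary phase. The route is rejoined at 7.

**Step 9.** Oxidation may start at the neopentyl alcohol, or the intermediate aldehyde may form a hemiacetal with the tertiary hydroxyl; either would give an isomeric lactone. Fallback: the route sets out from 11, where the two primary oxygens are still differentiated. Acetylation of the only reactive hydroxyl (Ac2O, pyridine) gives the acetate F4, and Bu4NF gives the alcohol F5. Oxidation with 2,2,6,6-tetramethylpiperidin-1-oxyl and PhI(OAc)2 in aqueous MeCN gives the acid F6. K2CO3 in MeOH followed by acidification frees the hydroxy acid F7, which closes to 15.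

**Step 11.** Oxidative opening of the furan by the chromium reagent, or ionisation and elimination of the tertiary allylic alcohol, may erode the material. Fallback: the route sets out from 16. O3ReOSiPh3 (2 mol%, Et2O, 0 °C) shifts the hydroxyl to give the secondary allylic alcohol F8, which MnO2 in CH2Cl2 oxidises to 17.

**Step 13.** Deprotonation may not stay on the methyl ketone, or proton exchange among enolates may occur before silylation; either gives mixtures of enol ethers. Fallback: the route sets out from 18, isolated by leaving out the acid hydrolysis of step 12, so that no enolisation is needed. t-BuMe2SiOTf (1.1 equiv) with 2,6-di-tert-butylpyridine in CH2Cl2 at −78 °C activates the enone, and the ethyl enol ether adds to C-f while the ring A oxygen is silylated. The resulting oxocarbenium triflate F9 is hydrolysed on quenching with aqueous NaHCO3. This gives 22 directly.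

**Step 16.** Hydride delivery from the concave face, or partial conjugate reduction, would give the wrong carbinol epimer or a saturated ketone. Fallback: the epimeric alcohol F10 is inverted and acetylated in one operation by Mitsunobu esterification (PPh3, diisopropyl azodicarboxylate, AcOH, THF, 0 °C). The route is rejoined at 27.

## Further compounds

F1 | step 14 | potassium enolate of the furyl methyl ketone of 19 | CC1=CC(=O)C[C@@]23COC(=O)C2=CC[C@@H](c2occc2C(=C)O[K])[C@@H]13
F2 | step 14 | pentacyclic ring A potassium enolate (C-b–OK, C-a=C-b) | [K]OC1=C[C@]2(C)CC(=O)c3ccoc3[C@@H]3CC=C4C(=O)OC[C@@]4(C1)[C@H]23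
F3 | step 4 | mirror image of 7 | O=C1CCC[C@]2(C(=O)OC)[C@H](CO[Si](C)(C)C(C)(C)C)C=C[C@H](c3occc3Br)[C@H]12
F4 | step 9 | acetate of 11 at the CH2OH on C-d | CC1(O)C=CC[C@@]2(COC(C)=O)[C@@H](CO[Si](C)(C)C(C)(C)C)C=C[C@@H](c3occc3Br)[C@@H]12
F5 | step 9 | desilylated acetate (free CH2OH on C-j) | CC1(O)C=CC[C@@]2(COC(C)=O)[C@@H](CO)C=C[C@@H](c3occc3Br)[C@@H]12
F6 | step 9 | acetoxy acid (CO2H on C-j) | CC1(O)C=CC[C@@]2(COC(C)=O)[C@@H](C(=O)O)C=C[C@@H](c3occc3Br)[C@@H]12
F7 | step 9 | hydroxy acid (CH2OH on C-d, CO2H on C-j) | CC1(O)C=CC[C@@]2(CO)[C@@H](C(=O)O)C=C[C@@H](c3occc3Br)[C@@H]12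
F8 | step 11 | secondary allylic alcohol (C-b–OH, C-f=C-a; either configuration at C-b) | CC1=CC(O)C[C@@]23COC(=O)C2=CC[C@@H](c2occc2Br)[C@@H]13
F9 | step 13 | pentacyclic ring A silyl enol ether with O-ethyl oxocarbenium triflate at the ring C carbonyl carbon | CC(C)(C)[Si](C)(C)OC1=C[C@]2(C)CC(=[O+]CC)c3ccoc3[C@@H]3CC=C4C(=O)OC[C@@]4(C1)[C@H]23.[O-]S(=O)(=O)C(F)(F)F
F10 | step 16 | C-b epimer of 26 | C=C1[C@H](O)C[C@@]23COC(=O)C2=CC[C@H]2c4occc4C(=O)C[C@]1(C)[C@H]23
A1 | alternative 1 | cis-fused lactone enone aldehyde | O=C[C@@H]1CC=C2C(=O)OC[C@]23C=CC(=O)C[C@H]13
A2 | alternative 2 | cis-decalin keto lactone | O=C1C[C@](C)(CCO[Si](C)(C)C(C)(C)C)[C@@H]2C(c3ccco3)=CC[C@H]3C(=O)OC[C@@]23C1(OC)OC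
A3 | alternative 3 | deacetyl CNP0273675.2 (identical with 26) | C=C1[C@@H](O)C[C@@]23COC(=O)C2=CC[C@H]2c4occc4C(=O)C[C@]1(C)[C@H]23
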